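Time first: 25 min is twice the last reading of ash and elm, and elm's tris adduct moves by 1.2 percentage points between 8.00 min and 12.0 min, about the scatter, so I take your asked figures as end values.

common to all: starting material 0.020 M

|  | coupling partner | remark | time |
|---|---|---|---|
| ash | 0.013 M | run made earlier |  |
| elm | 0.072 M | run made earlier |  |
| Saturday's | 0.0160 M |  | 25 min |
| Monday's | 0.0600 M |  | 25 min |
| Thursday's | 0.0800 M |  | 25 min |

| run | time / min | tris adduct / % | starting material / % |
|---|---|---|---|
| ash | 1.00 | 3.2 | 37.0 |
| ash | 1.50 | 6.5 | 36.1 |
| ash | 3.00 | 7.7 | 33.4 |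
| ash | 5.00 | 9.6 | 30.5 |
| ash | 8.00 | 9.8 | 30.5 |
| ash | 12.0 | 10.7 | 30.4 |
| elm | 1.00 | 56.2 | 12.8 |
| elm | 1.50 | 63.2 | 8.5 |
| elm | 3.00 | 76.5 | 3.7 |
| elm | 5.00 | 83.6 | 1.6 |
| elm | 8.00 | 86.7 | 1.8 |
| elm | 12.0 | 87.9 | 0 |

(scatter of a reading: 1 percentage point)

* how much tris adduct is there at the end, in percent of the starting material charged: for each flask in turn (Saturday's, Monday's, Thursday's)



Each starting material takes 3 coupling partners to reach tris adduct, so I count partner in equivalents of the charge, e. I carry one number, the selectivity factor: tris adduct made per unit of charge lost elsewhere, per equivalent of mean partner, where the mean e − 3/2 lies halfway between the charge and what full conversion to tris adduct leaves. Elm, with 3.60 equivalents and 87.9% tris adduct, gives a reading of 3.46.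

Multiplying by the mean partner gives the ratio of tris adduct to loss. My figure for Thursday's flask is 89.6%, and for Monday's flask 83.8%. Saturday's flask holds 0.800 equivalents, fewer than 3, so the factor doesn't apply there. I scale ash by its partner charge instead and get 13.2%.

Your forecast reads 14%, 81% and 90%, with “the partition steeper than first order in partner”. My factor is first order, and for Monday's flask I stand 2.8 points higher.

The flasks give 15.4%, 82.8% and 89.9%.

    coupling partner + first product → bis adduct (k = 4.50 M⁻¹ s⁻¹)
    starting material ⇌ dormant form (K = 1.10, k = 0.0460 s⁻¹)
    first product → side product (k = 0.0240 s⁻¹)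
    coupling partner + bis adduct → tris adduct (k = 1.80 M⁻¹ s⁻¹)
    starting material + coupling partner → first product (k = 0.840 M⁻¹ s⁻¹)

Read back from these results, the selectivity factor is 3.56 for Thursday's flask and 3.21 for Monday's, against the reading of 3.46 from elm. In Saturday's flask, half of the turnover to bis adduct is done by 0.608 min, while half of the turnover to side product takes until 1.63 min. With coupling partner at 0% at 25.0 min, Saturday's flask still holds 27.1% starting material and 29.8% dormant form.

The data are calculated for substances that don't exist; the scatter is artificial.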